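Amounts first: at 40.0 min the substrate stands at 50.0% in the epsilon run and 49.9% in the eta run, though their second nucleophile charges are 1.40 and 1.70 of the substrate charge.

all flasks: substrate 0.10 M; gas 7.4 mM (held)

| flask | second nucleophile | remark | time |
|---|---|---|---|
| epsilon | 0.14 M | run made earlier |  |
| eta | 0.17 M | run made earlier |  |
| noon | 0.180 M |  | 50 min |
| summer | 0.220 M |  | 50 min |
| dusk | 0.260 M |  | 50 min |

| run | time / min | other capture product / % | substrate / % | isomer of the product / % | target / % |
|---|---|---|---|---|---|
| epsilon | 6.00 | 9.5 | 89.2 | 0 | 0.5 |
| epsilon | 12.0 | 18.1 | 80.7 | 1.2 | 1.0 |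
| epsilon | 20.0 | 28.0 | 71.1 | 0 | 1.3 |
| epsilon | 25.0 | 33.0 | 64.5 | 0.6 | 1.5 |
| epsilon | 30.0 | 38.5 | 58.5 | 1.7 | 1.5 |
| epsilon | 40.0 | 46.4 | 50.0 | 1.5 | 1.7 |
| eta | 6.00 | 9.7 | 90.2 | 0 | 0 |
| eta | 12.0 | 18.0 | 81.8 | 0.6 | 1.0 |
| eta | 20.0 | 27.7 | 70.7 | 0.8 | 0.8 |
| eta | 25.0 | 33.2 | 64.4 | 1.1 | 1.2 |
| eta | 30.0 | 38.6 | 58.7 | 0.9 | 1.3 |
| eta | 40.0 | 47.8 | 49.9 | 1.9 | 1.2 |

(readings scatter by 0.5 percentage points)

- the analysis behind the earlier runs scatters by 0.5 percentage points, standard deviation
- at the start none of the gas is in solution

1. which of these there is most of at the end, counted by the substrate in it, noon (isomer of the product / target / other capture product / substrate)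
2. which of these there is most of at the end, counted by the substrate in it, summer (isomer of the product / target / other capture product / substrate)
3. which of these there is most of at the end, counted by the substrate in it, dusk (isomer of the product / target / other capture product / substrate)
4. the largest of these amounts at the end, in percent of the substrate charged, noon
5. the largest of these amounts at the end, in percent of the substrate charged, summer
6. the largest of these amounts at the end, in percent of the substrate charged, dusk

So second nucleophile does not enter the rate-limiting step of substrate loss. Taken as first order, that loss leaves 42.0% of the substrate at 50 min in noon, summer and dusk, and 58.0% has been consumed. The dispute is over how that consumed part divides.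

The first chemist holds the share flat. Target plus isomer of the product read 3.20% in the epsilon run and 3.10% in the eta run at 40.0 min, equal within the scatter. Other capture product therefore keeps its read share of 93.7%, which gives 54.3% in each flask.

The second chemist, and I side with her, takes the fast step after the slow one as settled: whatever the slow step releases is shared at once between second nucleophile and a rival fed by the held gas. The carried quantity is the rival's worth, the amount of second nucleophile, as a fraction of the substrate charge, that would take as much as the rival takes. It is the ratio of target plus isomer to other capture product, multiplied by the mean second nucleophile, which is the charge less half of what was consumed. The epsilon run reads 0.0806 and the eta run 0.0948, so I carry their mean, 0.0877.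

Other capture product is then the consumed part times mean second nucleophile over that mean plus the worth. With means of 1.51, 1.91 and 2.31, I commit to 54.8% for noon, 55.4% for summer and 55.8% for dusk.

The forecast, nearer the first chemist's side though not her flat 54.3%, names other capture product in each flask at 54.4%, 54.6% and 54.8%, and expects “little change, perhaps slightly more capture product”.

The flasks give other capture product as the largest amount in each, at 54.8%, 55.4% and 55.9%, above substrate at 41.9%, a rise of 1.1 percentage points from noon to dusk.

    gas ⇌ first nucleophile, rate k1*(csat - [first nucleophile]) (kL = 0.0250 s⁻¹)
    target ⇌ isomer of the product (K = 1.80, k = 0.00100 s⁻¹)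
    first nucleophile + intermediate → target (k = 230 M⁻¹ s⁻¹)
    second nucleophile + intermediate → other capture product (k = 180 M⁻¹ s⁻¹)
    substrate ⇌ intermediate (K = 0.150, k = 2.90 × 10⁻⁴ s⁻¹)

The flat view belongs where mean second nucleophile far exceeds the worth, as in noon, at 1.51 against 0.0877. The neighbouring flask is noon with 0.072 M of second nucleophile, or 0.720 equiv. Its mean is 0.430, so the same worth gives 48.1% against the flat 54.3%. That flask gives 48.0% of other capture product, with substrate still at 41.9%, target at 4.99% and isomer of the product at 5.08%.

The data were computed on assumed constants, noise included.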